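In a one-step world each partner takes one substrate, and a charge simply removes its own amount. I tested that on elm, where it would have removed 13.0% of the substrate. The reading at 120 s showed 6.00% gone, less than that and beyond the scatter, so either partner was going somewhere else or elm was still unfinished at that reading.

| setting | elm | maple | dusk | winter | spring | summer | noon |
|---|---|---|---|---|---|---|---|
| substrate | 0.010 M | 0.010 M | 0.010 M | 0.010 M | 0.010 M | 0.010 M | 0.010 M |
| partner | 1.3 mM | 130 mM | 2.50 mM | 8.00 mM | 25.0 mM | 80.0 mM | 200 mM |
| remark | run made earlier | run made earlier |  |  |  |  |  |
| time |  |  | 4.0 min | 4.0 min | 4.0 min | 4.0 min | 4.0 min |

| run | time / s | first product / % | substrate / % |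
|---|---|---|---|
| elm | 10.0 | 5 | 101 |
| elm | 20.0 | 5 | 99 |
| elm | 30.0 | 3 | 98 |
| elm | 60.0 | 3 | 98 |
| elm | 120 | 0 | 94 |
| maple | 10.0 | 56 | 14 |
| maple | 20.0 | 45 | 5 |
| maple | 30.0 | 37 | 1 |
| maple | 60.0 | 34 | 2 |
| maple | 120 | 27 | 2 |

(readings scatter by 2 percentage points)
- "hardly changes" means that all values lie within two and a half points (for a concentration: within two and a half percent of the largest)
* amount of first product at the end, in percent of the substrate charged for dusk, winter, spring, summer, noon, in this order
* how that number moves from the first to the last of them (hardly changes / rises, then falls / rises all the way / falls all the way / falls, then rises)

Maple held partner in excess, more than substrate, so I first expected pseudo-first-order decay of substrate with one constant. The readings spoke against it. The logarithm of the substrate's fall grew by u = 1.97 in the first interval but by v = 1.03 in the second, less than before. Substrate was too small a charge to have used up that excess, so I inferred that partner wastes itself. If each interval gives the same fraction of the one before, the series sums to the total fall N: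

N = u·u/(u − v) = 4.13

R = c(maple)/N = 31.5 mM

I called R the reach, the partner charge that lowers substrate by a factor e, so that for a charge c, with the substrate charge held at 0.010 M and partner reckoned as lost by its own waste:

substrate left = exp(−c/R)

My objection was that u and v rest on two scattered readings, and that R came from a large charge. Elm, a separate run at a small charge, gives a check: the rule leaves 96.0% there, against the last reading of 94%, about one scatter away.

The row needs a crossing as well. In maple, first product fell after 56%, read with 14% substrate left. I took formation and further loss to be first order in partner, so that partner cancels in their ratio and the crest stands at a similar substrate level in these flasks. Partner then gives out before the crest at low charges and after it at high ones: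

c(cross) = R·ln(substrate charged/substrate at crest) = 61.9 mM

The crest may lie before that first reading, so this mark is rough, but it stands above spring and below noon. I committed to a row that rises, then falls, with its top at summer.

The forecast gave 1%, 3%, 10%, 18%, 14%, rises, then falls, expecting that “high partner would then erode the product more”.

The flasks gave 3.65%, 10.8%, 26.6%, 37.3%, 18.3%: rises, then falls, turning at 66 mM.

    substrate + partner → first product + by-product (k = 2.70 M⁻¹ s⁻¹)
    partner + first product → double product + by-product (k = 0.750 M⁻¹ s⁻¹)
    partner → decomposition product (k = 1.30 × 10⁻⁴ s⁻¹)
    partner → decomposed reagent (k = 0.0800 s⁻¹)
    first product ⇌ isomer of the product (K = 0.670, k = 0.0140 s⁻¹)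

The reach puts summer's substrate at 7.89%, and that flask holds 10.0%. For noon it gives 0.175%, and the flask holds 0.209%. Noon still keeps 18.3% first product partly because two things act together: partner decays to decomposed reagent, and isomer of the product returns to first product. Without that decay noon ends at 0.0201% first product, and without the way back at 0.900%.

Readings and results are simulated on assumed constants; noise was put on by code.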